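The data come from a simulation with constants of no real substance; scatter was added.

The question is how the substrate divides at the end of each flask, and how much first product green holds.

common to all: substrate 0.10 M

| run | reagent | remark | time |
|---|---|---|---|
| east | 0.049 M | run made earlier |  |
| north-west | 0.14 M | run made earlier |  |
| amber | 0.0800 M |  | 2.5 d |
| blue | 0.200 M |  | 2.5 d |
| green | 0.120 M |  | 2.5 d |

* which of these holds the largest part of the substrate at the end of amber (double product / first product / substrate)
* which of these holds the largest part of the substrate at the end of blue (double product / first product / substrate)
* which of these holds the largest part of the substrate at the end of green (double product / first product / substrate)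
* how much first product is there at the end of green, in percent of the substrate charged

| run | time / d | first product / % | substrate / % |
|---|---|---|---|
| east | 0.333 | 1 | 86 |
| east | 0.833 | 6 | 75 |
| east | 1.67 | 10 | 58 |
| east | 2.50 | 15 | 48 |
| north-west | 0.208 | 6 | 88 |
| north-west | 0.500 | 12 | 77 |
| north-west | 1.04 | 17 | 60 |
| north-west | 2.50 | 34 | 36 |

(scatter of a reading: 1.5 percentage points)

I start with east, where reagent at 0.049 M is charged below substrate at 0.10 M, so on paper it is the limiting reagent. At 2.50 d, east holds 0.0150 M of first product, and the rest, meaning substrate lost minus first product, is 0.0370 M. I take first product to hold one reagent and double product two, so the balance of the reagent allows 0.0170 M of double product, which is less than that rest, and so some substrate must leave without reagent.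

The rest is 37.0% in east and 30.0% in north-west, but first product climbs from 15% to 34%. So I divide c(first product) by c(rest) and by charged c(reagent), all at 2.5 d with substrate charged at 0.10 M, and call the mean of the two runs S, a selectivity factor 8.18 L mol⁻¹. East reads 8.27 L mol⁻¹ and north-west 8.10 L mol⁻¹, both worked from readings with a scatter of 1.5 percentage points.

The share of lost substrate in first product is then S·c(reagent)/(1+S·c(reagent)), which is 0.495 for green. Substrate interpolated in reagent between the two runs gives 38.6% for green, so I commit to 30.4% of first product, a rest of 31.0%, and substrate ahead. The same line, extended past north-west for blue, puts substrate ahead in amber, and first product ahead in blue, where the share is 0.621.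

The forecast gives substrate for amber, first product for blue, substrate for green and 29% (25% to 33%) of first product in green, lower than my figure, on the grounds of “parallel routes rather than a sequence”.

Green ends with 29.5% of first product, and the scheme is:

    substrate + reagent → first product + by-product (k = 0.0790 L mol⁻¹ h⁻¹)
    reagent + first product → double product + by-product (k = 0.00490 L mol⁻¹ h⁻¹)
    2 substrate → homo dimer (k = 0.0670 L mol⁻¹ h⁻¹)

Green's rest is nearly all homo dimer, which holds 32.1% of the substrate, each unit counted as two, against 0.515% in double product. Blue has lost 71.2% of its substrate, and the share of 0.621 makes that 44.2% of first product; blue holds 43.6%.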